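## Structural features

The target is a germacranolide: a ten-membered carbocycle (C1–C10) trans-fused at C6/C7 to an α-methylene-γ-butyrolactone (O–C6, C12=O, C11=C13). The ring carries an (E)-trisubstituted C4=C5 alkene (methyl C15 on C4), a trisubstituted 1,10-epoxide whose quaternary C10 bears the acetoxymethyl carbon C14, and a methacrylate on the C8 oxygen. Three stereocentres stand side by side, C6 (R), C7 (R) and C8 (S), with the C6 and C8 oxygens on one face (α) and the C7–C11 bond on the other (β). The epoxide carbons C1 (R) and C10 (R) lie across the ring, and the ring bonds to C2 and C9 are cis on the epoxide, so it derives from a ring-cis C1=C10 alkene. Fragile groups are the α-methylene lactone and the methacrylate (Michael acceptors, labile to base and hydride), the primary acetate, the lactone (translactonisation onto a free C8 hydroxyl) and the epoxide, which lies transannular to C4=C5 and cyclises under acid. The real difficulty is the medium ring itself, with two geometrically defined trisubstituted double bonds (one hidden in the epoxide) and three differentiated oxygen functions (C6, C8, C14). The key step exploits the fact that C1=C10 and C4=C5 flank the C2–C3 bridge. With C2=C3 added the ring is a cyclodeca-1(10),2,4-triene, the valence isomer of a cis-fused bicyclo[4.4.0]deca-1,3-diene (ring A: C1–C5 and C10; ring B: C5–C10) that has a C5–C10 bond.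

## Logic of the disconnections

**28 ⇒ 27 ⇒ 26.** The C8–O methacryloyl bond and then the C14–O acetyl bond are cut. Neither ester would survive enolate, diimide or fluoride chemistry, so both go on last. The forward steps must acylate the primary hydroxyl before the hindered secondary one and must stay non-acidic for the epoxide.

**26 ⇒ 25.** The two epoxide C–O bonds are cut to the ring-cis C1=C10 alkene. The C14 hydroxyl is allylic to that alkene and to no other, which gives site selectivity and reagent-chosen face selectivity. The forward step needs the tartrate enantiomer that leads to (1R,10R).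

**25 ⇒ 24 ⇒ 22 ⇒ 21.** The O–Si bonds are restored and C11=C13 is traced back through a C11–Se bond to a C11 methyl lactone. The methylene lactone would not survive diimide or irradiation, so it is unveiled only after the ring is secured. The forward elimination must go to the exocyclic side.

**21 ⇒ 20.** Two hydrogens are removed from C2 and C3. This reveals the conjugated triene that a pericyclic step can deliver. The forward reduction must pick the disubstituted C2=C3 bond and run below the temperature of thermal reclosure.

**20 ⇒ 19 (key).** The C5–C10 bond is re-formed. A flexible ten-membered triene becomes a rigid cis-decalin on which C6, C7 and C8 can be set by ring-controlled reactions. The forward step needs conrotation in the sense that turns H5 and C9 inward. The structures of 19 and 20 were checked atom by atom against 28: C6, C7 and C8 coincide, and conrotation of the cis-fused isomer gives ring-cis C1=C10 and E C4=C5. They are used unchanged.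

**19 ⇒ 16.** The C1=C2/C3=C4 diene is traced to a C2=C3 alkene with a tertiary hydroxyl on C4 (1,4-addition of water). Ring A then carries no carbonyl group and no conjugated diene during the work on ring B. The forward step must remove water strictly 1,4, without a cation that could reach C5.

**16 ⇒ 13 ⇒ 11.** The lactone C12–O6 bond is cut and C12 is taken down to the terminal carbon of an isopropenyl group. An isopropenyl group is inert to the alkoxides formed earlier, so the lactone can be closed only after C8–O is blocked. The forward steps need a hydroboration that ignores the ring alkene and an oxidation that touches only the primary alcohol.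

**11 ⇒ 10 ⇒ 9 ⇒ 8.** The silyl ethers are removed and the C7–C11 bond is cut to a 7,8-epoxide plus an isopropenyl nucleophile. One SN2 event then sets C7 and C8 trans, and the cis relation of the C6 and C8 oxygens follows from the epoxide. The forward steps demand attack at C7 rather than C8, and later a silylation that tells C8–OH from C6–OH.

**8 ⇒ 7 ⇒ 6 ⇒ 4.** The epoxide is cut to the C7=C8 alkene, with the C6 hydroxyl as the directing group. The C6–H and C14–H bonds are cut to a ketone and an ester, and C7=C8 to the saturated ketone. The forward reduction must deliver hydride to C6 from the face of H5. A dienophile already carrying C7 and C8 substituents was rejected: the diene would be expected to add anti to a C8 oxygen and give the wrong relation to the ring fusion.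

**4 ⇒ 3 + 2.** The C1–C10 and C4–C5 bonds are cut (Diels–Alder). This is the largest simplification: both rings, the quaternary C10 with its C14 carbon, the cis fusion and the latent diene arise from two small achiral partners. The forward step must be regioselective (CH2 terminus to C10) and enantioselective, since every later stereocentre is relayed from C5/C10.

**2 ⇒ 1.** The O–Si bond is cut to a β,γ-unsaturated ketone. That isomer is chosen because amine/silyl triflate enolisation of the conjugated pent-3-en-2-one would be expected to give mainly the cross-conjugated 2-silyloxy-1,3-diene.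

## Other disconnections considered

**Alternative 1:** The cut is at C9–C10 and O–C8. Forward, NaOCl oxidises aldoxime A1 to a nitrile oxide, which adds across the C7 vinyl group (C8=C9) and closes the carbocycle and a bridging isoxazoline in A2.
- In its favour: the key step makes a skeletal C–C bond, the C8–O bond and the C8 stereocentre at once. The dipole is a rigid, reactive terminus that helps medium-ring closure, and the isoxazoline is a masked C8-hydroxy C10-ketone.
- Against it here: C14 and the C1=C10 double bond are absent from A2. After N–O cleavage the C10 ketone must be turned into a ring-cis trisubstituted alkene bearing C14, with new regiochemical (C1 versus C9) and geometric problems. The facial course at C8 rests on a single neighbouring stereocentre, and nitrile oxide dimerisation competes at the dilution needed.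
- Comparison: structurally it is better than the chosen plan in what the key step builds (a bond and a stereocentre against none). It is worse in what it leaves open (C1=C10 geometry, C14, the methylene lactone). Mechanistically it is a thermal concerted [3+2] cycloaddition and needs no cold handling, which is an advantage. In step economy the gain is likely consumed by the steps after A2.

**Alternative 2:** The cut is at C1=C10. Forward, LiCl and DBU generate the phosphonate anion of A3, which condenses with the C1 aldehyde (Horner–Wadsworth–Emmons) to give the alkylidene ester A4.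
- In its favour: the key step forms the C1=C10 bond with C14 already attached at the ester level, and the usual E preference of the olefination corresponds to the ring-cis geometry wanted. The C11 methylene is present from the start, so no selenium chemistry is needed, and the conditions are mild and scalable.
- Against it here: a ten-membered ring must be closed by a bimolecular-type olefination against transannular strain, so oligomerisation and eroded E/Z control are real risks. The acyclic C6–C8 triad must be made first. The lactone is built only after ring closure, through two p-methoxybenzyl removals and an oxidation in the presence of the diene.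
- Comparison: on double-bond geometry it is the equal of the chosen plan (olefination selectivity against torquoselectivity) and better on the methylene lactone. Mechanistically it is ionic and needs no photochemistry, which is an advantage. It is weaker on ring-closure entropy, where the valence isomerisation has no such penalty, and probably no shorter overall.

**Alternative 3:** The cut is at C5–C6 and at the lactone C12–O bond. Forward, CrCl2 (divalent chromium) with catalytic NiCl2 converts the vinyl iodide of A5 into an alkenylchromium that adds to the C6 aldehyde (Nozaki–Hiyama–Kishi), and the C6 alkoxide lactonises onto the acrylate ester to give A6.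
- In its favour: A6 is identical with 24 of the chosen route, so the last four steps are shared. The key step makes a skeletal bond, the C6 stereocentre and the lactone at once. The C4=C5 geometry is carried from the vinyl iodide, and the methylene lactone needs no separate installation.
- Against it here: the 6α/7β relation depends on macrocyclic diastereoselectivity. C7 in A5 is α to an aldehyde and allylic to the acrylate, so it is prone to epimerisation and conjugation. A5 needs two geometrically pure trisubstituted alkenes and the C7/C8 pair made in acyclic form. Stoichiometric chromium at high dilution is a burden on scale.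
- Comparison: it is better than the chosen plan in bond and stereocentre count of the key step and in avoiding the thermally labile triene, diimide and selenium. It is equal from 24 onward. It is weaker in that its key stereocentre is set in a flexible macrocyclic transition state rather than on a rigid decalin.

Key step: step 12

## Conventions and assumptions

- Germacrane numbering is used for all intermediates: ring A is C1, C2, C3, C4, C5, C10 and ring B is C5–C10; C14 is on C10, C15 on C4, C11–C13 on C7. β is the face of H6 and of the C7–C11 bond; α is the face of the C6 and C8 oxygens.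
- The enantiomer of the boron catalyst in step 2 is chosen so that the drawn configuration of 4 is formed.
- Assumption: pent-4-en-2-one is a catalogue chemical; otherwise it is one oxidation from pent-4-en-2-ol.

## Steps

Step 1
Reactants: 1 pent-4-en-2-one
Product: 2 (Z)-triethyl(penta-2,4-dien-2-yloxy)silane
Conditions: Et3SiOTf, Et3N, CH2Cl2, −78 → 0 °C
Reagents that add atoms: triethylsilyl trifluoromethanesulfonate, CC[Si](CC)(CC)OS(=O)(=O)C(F)(F)F
Why: Soft enolisation (O-silylation, then amine deprotonation): the C3 hydrogens are both allylic and α to the carbonyl, so deprotonation there rather than at the methyl group should give the through-conjugated dienol ether; the Z isomer (oxygen cis to the vinyl group), the usual outcome, is also the one that reaches the s-cis conformation with only oxygen turned inward.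

Step 2
Reactants: 3 methyl 3-oxocyclohex-1-ene-1-carboxylate; 2 (Z)-triethyl(penta-2,4-dien-2-yloxy)silane
Product: 4 cis-fused keto ester (2-ene; 4α-methyl-4β-triethylsilyloxy; 6-oxo; 5β-H; 10β-CO2Me)
Conditions: 1-(2-methylphenyl)-3,3-diphenyltetrahydro-1H,3H-pyrrolo[1,2-c][1,3,2]oxazaborole·HNTf2 (20 mol %; the enantiomer that delivers 4), CH2Cl2, −78 → −40 °C
Reagents that add atoms: none
Why: Catalytic enantioselective Diels–Alder reaction (normal electron demand, chiral boron Lewis acid on the ketone of 3): the unsubstituted diene terminus, which has the largest HOMO coefficient in a 1-oxygenated diene, bonds to C10 (β to the ketone) and the oxygenated terminus to C5. Suprafacial addition to the ring alkene fixes the cis fusion (H5 and CO2Me on one face), and the catalyst blocks one enantioface and so sets C5 and C10 absolutely; C4 (ketone-endo mode expected) is destroyed later.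

Step 3
Reactants: 4 cis-fused keto ester
Product: 6 cis-fused 2,7-dien-6-one ester (4α-methyl-4β-triethylsilyloxy; 10β-CO2Me), via C6 trimethylsilyl enol ether 5 (not isolated)
Conditions: LDA, Me3SiCl, THF, −78 °C; then Pd(OAc)2, MeCN, rt
Reagents that add atoms: none
Why: Saegusa–Ito dehydrogenation: kinetic deprotonation takes the unhindered C7 methylene (C5–H lies between two quaternary carbons), and divalent palladium converts the silyl enol ether into the C7=C8 enone by β-hydride elimination from C8; no stereocentre is touched.

Step 4
Reactants: 6 cis-fused 2,7-dien-6-one ester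
Product: 7 2,7-diene-6α,14-diol (4β-triethylsilyloxy)
Conditions: i-Bu2AlH, CH2Cl2, −78 → 0 °C; aq. potassium sodium tartrate
Reagents that add atoms: none
Why: Aluminium hydride reduction (1,2-reduction of the enone and ester-to-alcohol reduction): the bulky hydride should reach C6 from the β face, the convex side of the cis-decalin next to H5, because ring A with its quaternary C4 covers the α face; this gives the 6α-alcohol (H6 cis to H5). The neopentyl ester is reduced to the C14 alcohol in the same operation.

Step 5
Reactants: 7 2,7-diene-6α,14-diol
Product: 8 7α,8α-epoxy-2-ene-6α,14-diol (4β-triethylsilyloxy)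
Conditions: VO(acac)2 (5 mol %), t-BuOOH, CH2Cl2, 0 °C → rt
Reagents that add atoms: tert-butyl hydroperoxide, CC(C)(C)OO
Why: Hydroxyl-directed epoxidation by a vanadium alkyl peroxide: the C6 vanadate delivers oxygen to the face of C7=C8 on which the hydroxyl stands, giving the epoxide cis to the alcohol (C7 and C8 oxygens α). The ring A alkene has no free allylic hydroxyl and the remote primary alcohol directs far more slowly.

Step 6
Reactants: 8 7α,8α-epoxy-2-ene-6α,14-diol
Product: 9 7β-isopropenyl-2-ene-6α,8α,14-triol (4β-triethylsilyloxy)
Conditions: CH2=C(CH3)MgBr, CuI (20 mol %), THF, −30 → 0 °C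
Reagents that add atoms: isopropenylmagnesium bromide, CC(=C)[Mg]Br
Why: Copper-catalysed SN2 opening of an epoxide by a Grignard reagent: attack must be anti to the epoxide oxygen and trans-diaxial; at C8 the incoming group would be syn-axial to the C14 group on C10, at C7 it meets only hydrogens, and cuprates open 2,3-epoxy alcoholates next to the carbinol carbon. Inversion at C7 sets the 7β-isopropenyl group and leaves the 8α-hydroxyl, trans to it and cis to the C6 hydroxyl.

Step 7
Reactants: 9 7β-isopropenyl-2-ene-6α,8α,14-triol
Product: 10 7β-isopropenyl-2-ene-4β,6α,8α,14-tetraol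
Conditions: Bu4NF, THF, 0 °C → rt
Reagents that add atoms: none
Why: Fluoride-mediated desilylation: the tertiary triethylsilyl ether is the only silyl group present, so it is removed cleanly before the permanent silyl ethers go on; the tertiary allylic alcohol is needed free in step 11.

Step 8
Reactants: 10 7β-isopropenyl-2-ene-4β,6α,8α,14-tetraol
Product: 11 8α,14-bis(tert-butyldimethylsilyl) ether of 10 (4β- and 6α-hydroxyls free)
Conditions: t-BuMe2SiCl (2.2 equiv), imidazole, DMF, 0 °C
Reagents that add atoms: tert-butyldimethylsilyl chloride, CC(C)(C)[Si](C)(C)Cl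
Why: Regioselective silylation under kinetic control: the primary C14 hydroxyl and the less hindered secondary C8 hydroxyl should react, whereas the C6 hydroxyl is shielded by C5 and the adjacent quaternary C4, and the tertiary C4 hydroxyl is inert to this reagent.

Step 9
Reactants: 11 8α,14-bis-silyl ether
Product: 13 6α,12-diol with a 7β-(1-hydroxypropan-2-yl) group (C11 epimers), via B-alkyl-9-BBN adduct 12 (not isolated)
Conditions: 9-BBN, THF, 0 °C → rt; then NaOH, H2O2, 0 °C
Reagents that add atoms: hydrogen peroxide, OO
Why: Hydroboration–oxidation (anti-Markovnikov): 9-BBN adds to the unhindered 1,1-disubstituted alkene far faster than to the cis-disubstituted ring alkene next to quaternary C4, and alkaline peroxide replaces boron by hydroxyl to give the C12 primary alcohol. C11 forms as a mixture of epimers, which is levelled in step 10.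

Step 10
Reactants: 13 6α,12-diol (C11 epimers)
Product: 16 4β-hydroxy-2-en-6α,12-olide (11α-methyl; 8α,14-bis-silyl ether), via C12 lactol 14 (not isolated), via 11β-methyl lactone 15 (not isolated)
Conditions: (2,2,6,6-tetramethylpiperidin-1-yl)oxyl (10 mol %), PhI(OAc)2, CH2Cl2, rt; then DBU, PhMe, 60 °C
Reagents that add atoms: none
Why: Oxoammonium-mediated oxidative lactonisation of a 1,4-diol: the nitroxyl/trivalent iodine system oxidises only the primary alcohol, the aldehyde closes onto the free C6 hydroxyl (C8–O is silylated) and the lactol is oxidised to the trans-fused γ-lactone. The amidine base then equilibrates C11 through the enol to the more stable 11α-methyl epimer (methyl trans to C8).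

Step 11
Reactants: 16 4β-hydroxy-2-en-6α,12-olide
Product: 19 cis-fused hexalin 1,3-diene lactone (1,3-diene; 5β-H; 10β-CH2OSi; 8α-OSi; 11α-methyl), via C4 sulfenate ester 17 (not isolated), via C2 allylic sulfoxide 18 (not isolated)
Conditions: 2,4-(O2N)2C6H3SCl, Et3N, ClCH2CH2Cl, 0 → 50 °C
Reagents that add atoms: none
Why: Formal 1,4-dehydration by a sulfenate-to-sulfoxide [2,3]-sigmatropic shift (Mislow–Evans rearrangement run towards the sulfoxide) followed by sulfoxide syn-elimination: the sulfenate of the tertiary allylic alcohol moves sulfur to C2 and the double bond to C3=C4, and the electron-poor aryl sulfoxide then eliminates with a C1 hydrogen, the only sp3 β-hydrogens available. The diene can therefore form only as C1=C2–C3=C4, with no cation that could reach C5.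

Step 12
Reactants: 19 cis-fused hexalin 1,3-diene lactone
Product: 20 cyclodeca-1(10),2,4-triene lactone (1(10)-ring-cis; 2Z; 4E)
Conditions: hν (254 nm, quartz), degassed Et2O–pentane, −78 °C
Reagents that add atoms: none
Why: Photochemical 6π electrocyclic ring opening: excitation of the cyclohexa-1,3-diene of ring A (the only chromophore at 254 nm, since the lactone and alkylsilyl ethers are transparent and no aryl group is present) is followed by conrotatory cleavage of the doubly allylic C5–C10 bond. The closest known reaction type is the light-induced opening of hexalin (eudesmane-type) 1,3-dienes to cyclodeca-1,3,5-trienes, the carbocyclic counterpart of the provitamin D to previtamin D change. No ring-closing bond is made: the ten-membered ring arises by scission of the bond shared by rings A and B, so no mode of closure applies and no skeletal bond or stereocentre is created; only the geometry of two double bonds is new. Conrotation of a cis-fused diene must turn one member of each cis pair inward; turning H5 and the ring carbon C9 inward leaves the bulky CH2OSi group on C10 and the lactone-bearing C6 outside, whereas the other sense would force both inward. The favoured sense puts C9 cis to C2 across C1=C10 (ring-cis) and C6 trans to C3 across C4=C5 (E), the geometries hidden in the target, while C2=C3 stays Z. The selectivity needed is therefore torquoselectivity, secured by the cis fusion and the size differences H5 versus C6 and C9 versus C14. Low temperature and limited conversion guard against thermal disrotatory reclosure and secondary photoisomerisation, and the triene is carried cold into step 13.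

Step 13
Reactants: 20 cyclodeca-1(10),2,4-triene lactone
Product: 21 germacra-1(10),4-dien-6α,12-olide (1(10)-ring-cis; 4E; 11α-methyl; 8α,14-bis-silyl ether)
Conditions: KO2CN=NCO2K, AcOH, MeOH–CH2Cl2, −40 → −20 °C
Reagents that add atoms: none
Why: Diimide reduction (concerted syn transfer of H2 from HN=NH made by acid decarboxylation of the azodicarboxylate): diimide prefers the least substituted and most strained alkene, here the cis-disubstituted C2=C3 bond at the centre of the twisted triene, over the two trisubstituted bonds. Saturating C2–C3 ends any electrocyclic reclosure.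

Step 14
Reactants: 21 germacra-1(10),4-dien-6α,12-olide
Product: 22 11β-phenylselanyl-11α-methyl lactone
Conditions: LDA, THF, −78 °C; then PhSeBr, −78 °C
Reagents that add atoms: phenylselenenyl bromide, Br[Se]c1ccccc1
Why: α-Selenenylation of a lactone enolate: LDA forms the C11 enolate (the C11 configuration is erased) and the selenium electrophile should enter trans to the axial H7 of the trans-fused lactone, placing selenium β and methyl α.

Step 15
Reactants: 22 11β-phenylselanyl-11α-methyl lactone
Product: 24 11(13)-methylene lactone (8α,14-bis-silyl ether), via selenoxide 23 (not isolated)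
Conditions: H2O2, pyridine, CH2Cl2, 0 °C → rt
Reagents that add atoms: none
Why: Selenoxide syn-elimination: the selenoxide eliminates with a hydrogen of the C13 methyl group, the only β-hydrogens syn to selenium because H7 is on the opposite face, so the exocyclic α-methylene lactone should form rather than the endocyclic butenolide. Pyridine buffers the selenenic acid so that the trisubstituted alkenes are not epoxidised.

Step 16
Reactants: 24 11(13)-methylene lactone bis-silyl ether
Product: 25 8α,14-diol
Conditions: HF·pyridine, pyridine, THF, 0 °C → rt
Reagents that add atoms: none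
Why: Buffered acidic fluoride desilylation: both silyl ethers are cleaved without forming the C8 alkoxide that could translactonise to the 8,12-olide or add to the methylene lactone, as basic fluoride might; the pyridine buffer keeps the acid-sensitive 1(10),4-diene intact.

Step 17
Reactants: 25 8α,14-diol
Product: 26 (1R,10R)-1,10-epoxy-8α,14-diol
Conditions: Ti(OiPr)4, D-(−)-diethyl tartrate, t-BuOOH, 4 Å MS, CH2Cl2, −20 °C
Reagents that add atoms: tert-butyl hydroperoxide, CC(C)(C)OO
Why: Sharpless asymmetric epoxidation of the C14 allylic alcohol: the titanium tartrate delivers oxygen only to C1=C10 (C4=C5 has no free allylic hydroxyl), and the face is chosen by the tartrate. L-(+)-Tartrate leads to the (2S) epoxy alcohol series, which here would be (1S,10S), so the D-(−)-ester is used for (1R,10R); the cis ring bonds follow from the ring-cis alkene, and no substituent is cis to the hydroxymethyl group.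

Step 18
Reactants: 26 (1R,10R)-1,10-epoxy-8α,14-diol
Product: 27 14-O-acetyl-(1R,10R)-1,10-epoxy-8α-ol
Conditions: Ac2O (1.1 equiv), 2,4,6-collidine, CH2Cl2, −20 → 0 °C
Reagents that add atoms: acetic anhydride, CC(=O)OC(C)=O
Why: Selective O-acetylation under a weak, hindered base: the primary C14 hydroxyl reacts much faster than the hindered secondary C8 hydroxyl at low temperature, and the medium is mild enough for the epoxide and the methylene lactone.

Step 19
Reactants: 27 14-O-acetyl-(1R,10R)-1,10-epoxy-8α-ol
Product: 28 target (CNP0150481.4)
Conditions: methacrylic anhydride, Et3N, 4-(dimethylamino)pyridine (cat.), CH2Cl2, 0 °C → rt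
Reagents that add atoms: methacrylic anhydride, C=C(C)C(=O)OC(=O)C(C)=C
Why: Nucleophile-catalysed esterification through the acylpyridinium ion: the remaining secondary C8 hydroxyl is acylated with retention, completing the target without exposing the epoxide to acid.

## Compound list

1 | pent-4-en-2-one | CC(=O)CC=C | starting material
2 | (Z)-triethyl(penta-2,4-dien-2-yloxy)silane | C=C/C=C(C)\O[Si](CC)(CC)CC | intermediate
3 | methyl 3-oxocyclohex-1-ene-1-carboxylate | COC(=O)C1=CC(=O)CCC1 | starting material
4 | cis-fused keto ester: ring A 2-ene with 4α-methyl and 4β-triethylsilyloxy, ring B 6-ketone, 5β-H, 10β-CO2Me | COC(=O)[C@]12CC=C[C@](C)(O[Si](CC)(CC)CC)[C@H]1C(=O)CCC2 | intermediate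
5 | C6 trimethylsilyl enol ether of 4 (6-ene) | COC(=O)[C@]12CC=C[C@](C)(O[Si](CC)(CC)CC)[C@H]1C(O[Si](C)(C)C)=CCC2 | intermediate
6 | cis-fused 2,7-dien-6-one ester, 4α-methyl, 4β-triethylsilyloxy, 10β-CO2Me | COC(=O)[C@]12CC=C[C@](C)(O[Si](CC)(CC)CC)[C@H]1C(=O)C=CC2 | intermediate
7 | 2,7-diene-6α,14-diol, 4β-triethylsilyloxy | OC[C@]12CC=C[C@](C)(O[Si](CC)(CC)CC)[C@H]1[C@@H](O)C=CC2 | intermediate
8 | 7α,8α-epoxy-2-ene-6α,14-diol, 4β-triethylsilyloxy | OC[C@]12CC=C[C@](C)(O[Si](CC)(CC)CC)[C@H]1[C@@H](O)[C@H]3O[C@H]3C2 | intermediate
9 | 7β-isopropenyl-2-ene-6α,8α,14-triol, 4β-triethylsilyloxy | OC[C@]12CC=C[C@](C)(O[Si](CC)(CC)CC)[C@H]1[C@@H](O)[C@H](C(C)=C)[C@@H](O)C2 | intermediate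
10 | 7β-isopropenyl-2-ene-4β,6α,8α,14-tetraol | OC[C@]12CC=C[C@](C)(O)[C@H]1[C@@H](O)[C@H](C(C)=C)[C@@H](O)C2 | intermediate
11 | 8α,14-bis(tert-butyldimethylsilyl) ether of 10, 4β- and 6α-hydroxyls free | CC(C)(C)[Si](C)(C)OC[C@]12CC=C[C@](C)(O)[C@H]1[C@@H](O)[C@H](C(C)=C)[C@@H](O[Si](C)(C)C(C)(C)C)C2 | intermediate
12 | B-alkyl-9-borabicyclo[3.3.1]nonane adduct of 11 (boron on C12; C11 both epimers) | CC(C)(C)[Si](C)(C)OC[C@]12CC=C[C@](C)(O)[C@H]1[C@@H](O)[C@H](C(C)CB3C4CCCC3CCC4)[C@@H](O[Si](C)(C)C(C)(C)C)C2 | intermediate
13 | 6α,12-diol: 7β-(1-hydroxypropan-2-yl) compound (C11 both epimers) | CC(C)(C)[Si](C)(C)OC[C@]12CC=C[C@](C)(O)[C@H]1[C@@H](O)[C@H](C(C)CO)[C@@H](O[Si](C)(C)C(C)(C)C)C2 | intermediate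
14 | C12 lactol (C11 and C12 both epimers) | CC(C)(C)[Si](C)(C)OC[C@]12CC=C[C@](C)(O)[C@H]1[C@H]3OC(O)C(C)[C@@H]3[C@@H](O[Si](C)(C)C(C)(C)C)C2 | intermediate
15 | 11β-methyl lactone (11-epimer of 16) | CC(C)(C)[Si](C)(C)OC[C@]12CC=C[C@](C)(O)[C@H]1[C@H]3OC(=O)[C@H](C)[C@@H]3[C@@H](O[Si](C)(C)C(C)(C)C)C2 | intermediate
16 | 4β-hydroxy-2-en-6α,12-olide, 11α-methyl, 8α,14-bis-silyl ether | CC(C)(C)[Si](C)(C)OC[C@]12CC=C[C@](C)(O)[C@H]1[C@H]3OC(=O)[C@@H](C)[C@@H]3[C@@H](O[Si](C)(C)C(C)(C)C)C2 | intermediate
17 | C4 2,4-dinitrobenzenesulfenate ester of 16 | CC(C)(C)[Si](C)(C)OC[C@]12CC=C[C@](C)(OSc4ccc(cc4[N+](=O)[O-])[N+](=O)[O-])[C@H]1[C@H]3OC(=O)[C@@H](C)[C@@H]3[C@@H](O[Si](C)(C)C(C)(C)C)C2 | intermediate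
18 | C2 allylic 2,4-dinitrophenyl sulfoxide (3-ene; sulfur β; sulfur configuration open) | CC(C)(C)[Si](C)(C)OC[C@]12C[C@H](S(=O)c4ccc(cc4[N+](=O)[O-])[N+](=O)[O-])C=C(C)[C@H]1[C@H]3OC(=O)[C@@H](C)[C@@H]3[C@@H](O[Si](C)(C)C(C)(C)C)C2 | intermediate
19 | cis-fused hexalin 1,3-diene lactone: 5β-H, 10β-CH2OSi, trans 6α,12-lactone, 11α-methyl, 8α-OSi | CC(C)(C)[Si](C)(C)O[C@H]1C[C@@]2(CO[Si](C)(C)C(C)(C)C)C=CC=C(C)[C@H]2[C@H]3OC(=O)[C@@H](C)[C@H]13 | intermediate
20 | cyclodeca-1(10),2,4-triene lactone: ring-cis C1=C10, Z C2=C3, E C4=C5 | CC(C)(C)[Si](C)(C)O[C@H]1C/C(CO[Si](C)(C)C(C)(C)C)=C\C=C/C(C)=C/[C@H]2OC(=O)[C@@H](C)[C@H]12 | intermediate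
21 | germacra-1(10),4-dien-6α,12-olide: ring-cis C1=C10, E C4=C5, 11α-methyl, 8α,14-bis-silyl ether | CC(C)(C)[Si](C)(C)O[C@H]1C/C(CO[Si](C)(C)C(C)(C)C)=C\CC/C(C)=C/[C@H]2OC(=O)[C@@H](C)[C@H]12 | intermediate
22 | 11β-phenylselanyl-11α-methyl lactone | CC(C)(C)[Si](C)(C)O[C@H]1C/C(CO[Si](C)(C)C(C)(C)C)=C\CC/C(C)=C/[C@H]2OC(=O)[C@](C)([Se]c3ccccc3)[C@H]12 | intermediate
23 | selenoxide of 22 | CC(C)(C)[Si](C)(C)O[C@H]1C/C(CO[Si](C)(C)C(C)(C)C)=C\CC/C(C)=C/[C@H]2OC(=O)[C@](C)([Se](=O)c3ccccc3)[C@H]12 | intermediate
24 | 11(13)-methylene lactone, 8α,14-bis-silyl ether | CC(C)(C)[Si](C)(C)O[C@H]1C/C(CO[Si](C)(C)C(C)(C)C)=C\CC/C(C)=C/[C@H]2OC(=O)C(=C)[C@H]12 | intermediate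
25 | 8α,14-dihydroxy-germacra-1(10),4,11(13)-trien-6α,12-olide | O[C@H]1C/C(CO)=C\CC/C(C)=C/[C@H]2OC(=O)C(=C)[C@H]12 | intermediate
26 | (1R,10R)-1,10-epoxy-8α,14-diol | O[C@H]1C[C@]2(CO)O[C@@H]2CC/C(C)=C/[C@H]2OC(=O)C(=C)[C@H]12 | intermediate
27 | 14-O-acetyl-(1R,10R)-1,10-epoxy-8α-ol | O[C@H]1C[C@]2(COC(C)=O)O[C@@H]2CC/C(C)=C/[C@H]2OC(=O)C(=C)[C@H]12 | intermediate
28 | CNP0150481.4: 14-acetoxy-(1R,10R)-1,10-epoxy-8α-methacryloyloxy-germacra-4E,11(13)-dien-6α,12-olide | C=C(C)C(=O)O[C@H]1C[C@]2(COC(C)=O)O[C@@H]2CC/C(C)=C/[C@H]2OC(=O)C(=C)[C@H]12 | target

## Step count and least certain steps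

Total: 19 steps. Longest linear sequence: 19 steps (1 to 28); 3 enters at step 2.

**Step 12 (key step).** Most likely to go wrong: the reaction stops at a photostationary mixture while continued irradiation erodes the triene by secondary photoisomerisation, and any break in the cold chain lets the triene reclose thermally to hexalins; incomplete torquoselectivity would add the 1(10)E,4Z isomer. No intermediate of the route offers another way to cleave C5–C10, so the fallback keeps the electrocyclic opening but drains its product irreversibly. It sets out from 16. Babler–Dauben oxidative transposition with pyridinium chlorochromate should give the ring A 3-en-2-one F1. Kinetic enolisation at C1 (LDA, Me3SiCl) gives the 2-(trimethylsilyloxy)-1,3-diene F2. Irradiation at 254 nm opens F2 by the same conrotation to the trienol silyl ether F3, and protodesilylation at −40 °C (citric acid, MeOH) tautomerises it to the 2-oxo-1(10),4-diene F4, which cannot reclose. The carbonyl is then removed: Luche reduction gives the allylic alcohol F5, 1,1'-thiocarbonyldiimidazole gives the imidazolylthiocarbonate F6, and Barton–McCombie reduction (Bu3SnH, AIBN) delivers hydrogen to the less substituted end of the allyl radical, keeping C1=C10. The fallback returns to the route at 21.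

**Step 2.** Most likely to go wrong: insufficient enantiofacial discrimination on this β-carboxylated enone, or a stepwise Mukaiyama–Michael path with silyl transfer under the strongly acidic catalyst that leaves open-chain adducts. The fallback replaces catalysis by a covalent auxiliary and sets out from 3. Transesterification with (1R,2S,5R)-menthol (Ti(OEt)4, PhMe, reflux) gives the menthyl enone ester F7. Thermal cycloaddition with 2 without a Lewis acid gives two cis-fused diastereomers, which are separated, and the one with the configuration of 4 is the menthyl adduct F8. Saegusa–Ito dehydrogenation as in step 3 gives the menthyl dienone F9, and i-Bu2AlH releases the auxiliary and returns to the route at 7.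

**Step 4.** Most likely to go wrong: poor facial selectivity of hydride delivery if the angular ester on C10 hinders the β face, which would give the 6β-alcohol and relay the wrong configuration to C7 and C8. The fallback inverts rather than selects and sets out from 6. Luche reduction (NaBH4, CeCl3), which leaves the ester, would in that case give the 6β-alcohol F10. Mitsunobu reaction with 4-nitrobenzoic acid (PPh3, diisopropyl azodicarboxylate) inverts C6 to the 6α-(4-nitrobenzoate) F11, and i-Bu2AlH cleaves both esters and returns to the route at 7.

**Step 8.** Most likely to go wrong: insufficient discrimination between the C6 and C8 hydroxyls (over-silylation, or silylation of C6), which would send the lactonisation to the wrong oxygen. The fallback differentiates the two oxygens before the C8 hydroxyl exists and sets out from 8. Et3SiCl and imidazole give the tris(triethylsilyl) epoxide F12. The copper-catalysed opening of step 6 gives the 8α-alcohol F13, and t-BuMe2SiOTf with 2,6-lutidine gives the 8α-silyl ether F14. Mild acid (pyridinium p-toluenesulfonate, MeOH) removes the three triethylsilyl groups but not the secondary tert-butyldimethylsilyl ether, giving the 4β,6α,14-triol F15. Silylation of its primary hydroxyl (t-BuMe2SiCl, 1.1 equiv) returns to the route at 11.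

**Step 17.** Most likely to go wrong: mismatched double stereodifferentiation against the facial bias of the macrocycle, together with opening of the new epoxide by the transannular C4=C5 bond under tetravalent titanium, or translactonisation through the free C8 hydroxyl. The fallback stages the deprotection so that only the C14 hydroxyl is free during epoxidation and the C8 oxygen stays silylated until the end. It sets out from 24. Brief treatment with buffered HF·pyridine at 0 °C removes the primary allylic silyl ether first and gives the 14-alcohol F16. Catalytic Sharpless epoxidation with the D-(−)-tartrate (or, if reagent control fails, the vanadium-catalysed hydroxyl-directed variant) gives the epoxy alcohol F17. Acetylation as in step 18 gives the epoxy acetate F18, and buffered fluoride (Bu4NF, AcOH) frees the C8 hydroxyl and returns to the route at 27.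

## Further compounds

F1 | step 12 | ring A 3-en-2-one of the lactone series (from 16) | CC(C)(C)[Si](C)(C)OC[C@]12CC(=O)C=C(C)[C@H]1[C@H]3OC(=O)[C@@H](C)[C@@H]3[C@@H](O[Si](C)(C)C(C)(C)C)C2
F2 | step 12 | 2-(trimethylsilyloxy)-1,3-diene hexalin | CC(C)(C)[Si](C)(C)OC[C@]12C=C(O[Si](C)(C)C)C=C(C)[C@H]1[C@H]3OC(=O)[C@@H](C)[C@@H]3[C@@H](O[Si](C)(C)C(C)(C)C)C2
F3 | step 12 | ring-opened 2-(trimethylsilyloxy)cyclodeca-1(10),2,4-triene lactone | CC(C)(C)[Si](C)(C)O[C@H]1C/C(CO[Si](C)(C)C(C)(C)C)=C\C(O[Si](C)(C)C)=C/C(C)=C/[C@H]2OC(=O)[C@@H](C)[C@H]12
F4 | step 12 | 2-oxo-germacra-1(10),4-dien-6α,12-olide bis-silyl ether | CC(C)(C)[Si](C)(C)O[C@H]1C/C(CO[Si](C)(C)C(C)(C)C)=C\C(=O)C/C(C)=C/[C@H]2OC(=O)[C@@H](C)[C@H]12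
F5 | step 12 | 2-hydroxy-germacra-1(10),4-dien-6α,12-olide bis-silyl ether (C2 both epimers) | CC(C)(C)[Si](C)(C)O[C@H]1C/C(CO[Si](C)(C)C(C)(C)C)=C\C(O)C/C(C)=C/[C@H]2OC(=O)[C@@H](C)[C@H]12
F6 | step 12 | 2-O-(imidazol-1-ylthiocarbonyl) derivative of F5 | CC(C)(C)[Si](C)(C)O[C@H]1C/C(CO[Si](C)(C)C(C)(C)C)=C\C(OC(=S)n3ccnc3)C/C(C)=C/[C@H]2OC(=O)[C@@H](C)[C@H]12
F7 | step 2 | (1R,2S,5R)-menthyl 3-oxocyclohex-1-ene-1-carboxylate | CC(C)[C@@H]1CC[C@@H](C)C[C@H]1OC(=O)C1=CC(=O)CCC1
F8 | step 2 | menthyl ester analogue of 4 | CC(C)[C@@H]1CC[C@@H](C)C[C@H]1OC(=O)[C@]12CC=C[C@](C)(O[Si](CC)(CC)CC)[C@H]1C(=O)CCC2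
F9 | step 2 | menthyl ester analogue of 6 | CC(C)[C@@H]1CC[C@@H](C)C[C@H]1OC(=O)[C@]12CC=C[C@](C)(O[Si](CC)(CC)CC)[C@H]1C(=O)C=CC2
F10 | step 4 | 6β-hydroxy-2,7-diene methyl ester (C6 epimer, ester intact) | COC(=O)[C@]12CC=C[C@](C)(O[Si](CC)(CC)CC)[C@H]1[C@H](O)C=CC2
F11 | step 4 | 6α-(4-nitrobenzoyloxy)-2,7-diene methyl ester | COC(=O)[C@]12CC=C[C@](C)(O[Si](CC)(CC)CC)[C@H]1[C@@H](OC(=O)c3ccc(cc3)[N+](=O)[O-])C=CC2
F12 | step 8 | 4β,6α,14-tris(triethylsilyloxy)-7α,8α-epoxy-2-ene | CC[Si](CC)(CC)OC[C@]12CC=C[C@](C)(O[Si](CC)(CC)CC)[C@H]1[C@@H](O[Si](CC)(CC)CC)[C@H]3O[C@H]3C2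
F13 | step 8 | 7β-isopropenyl-8α-ol, 4β,6α,14-tris(triethylsilyl) ether | CC[Si](CC)(CC)OC[C@]12CC=C[C@](C)(O[Si](CC)(CC)CC)[C@H]1[C@@H](O[Si](CC)(CC)CC)[C@H](C(C)=C)[C@@H](O)C2
F14 | step 8 | 8α-(tert-butyldimethylsilyl) ether of F13 | CC[Si](CC)(CC)OC[C@]12CC=C[C@](C)(O[Si](CC)(CC)CC)[C@H]1[C@@H](O[Si](CC)(CC)CC)[C@H](C(C)=C)[C@@H](O[Si](C)(C)C(C)(C)C)C2
F15 | step 8 | 7β-isopropenyl-2-ene-4β,6α,14-triol 8α-(tert-butyldimethylsilyl) ether | OC[C@]12CC=C[C@](C)(O)[C@H]1[C@@H](O)[C@H](C(C)=C)[C@@H](O[Si](C)(C)C(C)(C)C)C2
F16 | step 17 | 14-hydroxy-8α-silyloxy-germacra-1(10),4,11(13)-trien-6α,12-olide | CC(C)(C)[Si](C)(C)O[C@H]1C/C(CO)=C\CC/C(C)=C/[C@H]2OC(=O)C(=C)[C@H]12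
F17 | step 17 | (1R,10R)-1,10-epoxy-14-hydroxy-8α-silyl ether | CC(C)(C)[Si](C)(C)O[C@H]1C[C@]2(CO)O[C@@H]2CC/C(C)=C/[C@H]2OC(=O)C(=C)[C@H]12
F18 | step 17 | (1R,10R)-1,10-epoxy-14-acetoxy-8α-silyl ether | CC(C)(C)[Si](C)(C)O[C@H]1C[C@]2(COC(C)=O)O[C@@H]2CC/C(C)=C/[C@H]2OC(=O)C(=C)[C@H]12
A1 | alternative 1 | open-chain aldoxime on a trans 4-vinyl-γ-lactone | C[C@@H]1C(=O)O[C@H](/C=C(C)/CCCC=NO)[C@H]1C=C
A2 | alternative 1 | bridged isoxazoline of the ten-membered carbocycle with trans lactone | C[C@@H]1C(=O)O[C@@H]2/C=C(C)/CCCC3=NO[C@@H](C3)[C@@H]12
A3 | alternative 2 | seco phosphonate aldehyde | CCOC(=O)C(P(=O)(OCC)OCC)C[C@H](O[Si](C)(C)C(C)(C)C)[C@@H](C(=C)COCc1ccc(OC)cc1)[C@H](OCc1ccc(OC)cc1)/C=C(C)/CCC=O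
A4 | alternative 2 | cyclodeca-1(10),4-diene with C14 ethyl ester | CC(C)(C)[Si](C)(C)O[C@H]1C/C(C(=O)OCC)=C\CC/C(C)=C/[C@@H](OCc2ccc(OC)cc2)[C@@H]1C(=C)COCc1ccc(OC)cc1
A5 | alternative 3 | seco vinyl iodide aldehyde acrylate | COC(=O)C(=C)[C@@H](C=O)[C@@H](O[Si](C)(C)C(C)(C)C)C/C(CO[Si](C)(C)C(C)(C)C)=C\CC/C(C)=C/I
A6 | alternative 3 | bis-silylated germacra-1(10),4-dienolide with α-methylene lactone (identical with 24) | CC(C)(C)[Si](C)(C)O[C@H]1C/C(CO[Si](C)(C)C(C)(C)C)=C\CC/C(C)=C/[C@H]2OC(=O)C(=C)[C@H]12
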